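We read this flask at 3.0 min, so we need to know how much coupling partner has come over from the gas by then, and which species took it.

    starting material ⇌ tautomer (K1 = 1.6, k1 = 0.012 s⁻¹)
    starting material + coupling partner → isomer of the product (k2 = 5.1 L mol⁻¹ s⁻¹)
    coupling partner + tautomer → target (k3 = 7.8 L mol⁻¹ s⁻¹)
    gas ⇌ coupling partner, rate k4*(csat - [coupling partner]) (k4 = 0.014 s⁻¹, csat = 14 mM)

starting material 0.050 M; gas 14 mM (held); time 3.0 min

- how much target there is at 3.0 min, in percent of the starting material charged
- concentration of coupling partner in solution at 3.0 min, in percent of saturation

- at the start none of coupling partner is dissolved
- run time (flask): 3.0 min

The charged starting material removes dissolved coupling partner at 0.255 s⁻¹, faster than the transfer coefficient of 0.014 s⁻¹ refills it. We therefore take gas transfer as the rate-limiting step and treat dissolved partner as a small correction. Delivery then runs at its ceiling, the transfer coefficient times the saturation concentration, and by the time of reading it comes to 70.6 % of the charge.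

With starting material and tautomer at equilibrium, the selectivity for target is 71.0 %. But tautomer starts from zero, and its relaxation time is 51.3 s. We call the lag toll the part of the charge delivered within one relaxation time, counted as going to the isomer of the product: 20.1 %. Selectivity times the delivery beyond the toll gives 35.8 % target.

The second way uses no toll. We let the tautomer's share of the pool rise exponentially from zero to its equilibrium value, so that at equal steps of time up to the reading it stands at 0.424, 0.556 and 0.597. The running selectivities for target at those times are 53.0 %, 65.7 % and 69.4 %, and the trapezoid rule over the delivery, starting from a selectivity of zero, gives 36.1 % target.

Both ways assume the same ceiling, so their agreement tests the toll and not the supply. For the correction, we take the pool left at equilibrium, which removes dissolved partner at 0.0995 s⁻¹. Balancing transfer against this removal puts dissolved partner at 12.3 % of saturation.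

The forecast gives 34 % and 10.5 %, both below our figures , on the grounds that “dissolved partner is consumed far faster than it arrives”. The simulation gives 33.5 % and 9.82 %.

Our target figure stands 2.4 percentage points above the flask. Now take the same flask left until 8.0 min. There the ceiling comes to 188 % of the charge, more than the charge itself, so the charge replaces the delivery. The toll contains no time and stays 20.1 %, which leaves 56.7 % target. That flask holds 0 % starting material, 0 % tautomer, 43.0 % isomer of the product and 57.0 % target.

The rate constants belong to no real substance; no experiment stands behind them.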